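**Plan**

- Numbering used throughout: 3,7-dioxabicyclo[3.3.0]octan-2-one, with C1 and C5 at the ring fusion, C2 the lactone carbonyl, O3, C4 (4-hydroxy-3-methoxyphenyl), C6H2, O7 and C8 (3,4-dihydroxyphenyl). The target is read as (1S,4S,5R,8S): cis-fused, both aryl groups exo.
- Retrosynthesis: the three phenols go back to benzyl ethers. Then C5–C6 and C1–C8 of the tetrahydrofuran ring are cut together, giving a carbonyl ylide (C6H2–O7–C8H-aryl) and (S)-5-aryl-furan-2(5H)-one. The butenolide is cut at its C=C (metathesis) and its ester C–O bond, back to a vinyl carbinol from O-benzylvanillin.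
- Enabling feature: O7 lies between C6H2 and the benzylic, aryl-stabilised C8, which is a C–O–C 1,3-dipole. The C1–C5 bond that this unit spans is the α,β-bond of the C2 lactone carbonyl, i.e. the alkene of a butenolide.
- Forward order: the lactone ring arises first (acylation, ring-closing metathesis). The tetrahydrofuran ring follows in one [3+2] cycloaddition that joins the two fragments, then debenzylation.
- Stereochemistry: C4 comes from a lipase resolution of the allylic alcohol. C1, C5 and C8 all come from the cycloaddition (attack anti to the C4 aryl group, suprafacial cis fusion, exo aryl).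

Key step: step 6

**Route**

Step 1
Reactants: 1 4-(benzyloxy)-3-methoxybenzaldehyde; 2 vinylmagnesium bromide
Product: 3 racemic 1-[4-(benzyloxy)-3-methoxyphenyl]prop-2-en-1-ol
Conditions: THF, −78 °C to 0 °C; aq. NH4Cl
Reagents that add atoms: vinylmagnesium bromide, C=C[Mg]Br
Why: Grignard 1,2-addition of the vinyl nucleophile to the aryl aldehyde should give the racemic allylic alcohol, the benzyl ether being inert.

Step 2
Reactants: 3 racemic 1-[4-(benzyloxy)-3-methoxyphenyl]prop-2-en-1-ol
Product: 4 (S)-1-[4-(benzyloxy)-3-methoxyphenyl]prop-2-en-1-ol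
Conditions: Novozym 435 (immobilised Candida antarctica lipase B), vinyl acetate, MTBE, 30 °C, to just past half conversion; chromatography
Reagents that add atoms: none
Why: Lipase-catalysed kinetic resolution by transesterification, in which the enzyme should acylate the R enantiomer (aryl as the large group, vinyl as the medium group, arranged as in (R)-1-phenylethanol) and leave the S alcohol, which fixes the future C4 configuration.

Step 3
Reactants: 4 (S)-1-[4-(benzyloxy)-3-methoxyphenyl]prop-2-en-1-ol; 5 acryloyl chloride
Product: 6 (S)-1-[4-(benzyloxy)-3-methoxyphenyl]prop-2-en-1-yl acrylate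
Conditions: Et3N, CH2Cl2, −20 °C to 0 °C; Et3N-deactivated silica
Reagents that add atoms: acryloyl chloride, C=CC(=O)Cl
Why: Esterification of the secondary alcohol with an acid chloride and amine base takes place at oxygen and should leave the carbinol stereocentre untouched.

Step 4
Reactants: 6 (S)-1-[4-(benzyloxy)-3-methoxyphenyl]prop-2-en-1-yl acrylate
Product: 7 (S)-5-[4-(benzyloxy)-3-methoxyphenyl]furan-2(5H)-one
Conditions: second-generation Grubbs catalyst [RuCl2(H2IMes)(PCy3)(=CHPh)] (5 mol%), CH2Cl2 (0.01 M), 40 °C
Reagents that add atoms: none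
Why: Ring-closing olefin metathesis of the allyl acrylate should close the five-membered lactone ring with loss of ethene under neutral conditions, which is needed because the aryl-bearing C5–H of the butenolide is base-labile.

Step 5
Reactants: 8 3,4-bis(benzyloxy)benzaldehyde; 9 (trimethylsilyl)methanol
Product: 10 1,2-bis(benzyloxy)-4-{bis[(trimethylsilyl)methoxy]methyl}benzene
Conditions: PPTS (cat.), benzene, reflux, Dean–Stark trap; Et3N quench
Reagents that add atoms: (trimethylsilyl)methanol, C[Si](C)(C)CO
Why: Acid-catalysed acetalisation with azeotropic removal of water should install two equivalent silylmethoxy groups, so that one can later leave and the other can act as the silyl-bearing ylide terminus.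

Step 6
Reactants: 7 (S)-5-[4-(benzyloxy)-3-methoxyphenyl]furan-2(5H)-one; 10 1,2-bis(benzyloxy)-4-{bis[(trimethylsilyl)methoxy]methyl}benzene
Product: 13 (1S,4S,5R,8S)-4-[4-(benzyloxy)-3-methoxyphenyl]-8-[3,4-bis(benzyloxy)phenyl]-3,7-dioxabicyclo[3.3.0]octan-2-one, via α-chloro ether 11 (not isolated), via carbonyl ylide 12 (not isolated)
Conditions: 10 (1.5 equiv), AcCl (1.5 equiv), CH2Cl2, 0 °C, then evaporation; 7, CsF (1.4 equiv, added last in portions), MeCN, 0 °C to rt
Reagents that add atoms: none
Why: Acetyl chloride exchanges one silylmethoxy group of 10 for chloride, 11 ionises to an aryl-stabilised oxocarbenium ion, fluoride cleaves its CH2–Si bond (1,3-elimination) to the ylide 12, and 12 adds as a 4π 1,3-dipole across the electron-poor C3=C4 bond of 7 in a concerted suprafacial [3+2] cycloaddition. The closest known reaction type is the fluoride-induced, silicon-based 1,3-elimination of α-chloroalkyl silylmethyl ethers to non-stabilised carbonyl ylides and their cycloaddition to acrylates, fumarates and maleimides. The tetrahydrofuran ring is closed by intermolecular [3+2] annulation that forms C5–C6 and C1–C8 at once, and only the cis-fused bicycle can result because the butenolide alkene is cis within its ring. C1 and C5 should be set by approach of the dipole to the alkene face anti to the aryl group on C5 of 7 (C4 of the target), and C8 by an exo transition state in which the E-configured aryl terminus of the ylide points away from the lactone ring. The step needs regioselectivity (CH2 terminus to the β-carbon, aryl-CH terminus to the α-carbon), which should follow from the larger HOMO coefficient and smaller size of the CH2 terminus, the larger LUMO coefficient at the β-carbon and the aryl stabilisation of positive charge at C8 in an asynchronous transition state. It also needs the acidic C5–H of 7 to survive, which is why fluoride is kept below the amount of 11 and added last at 0 °C.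

Step 7
Reactants: 13 (1S,4S,5R,8S)-4-[4-(benzyloxy)-3-methoxyphenyl]-8-[3,4-bis(benzyloxy)phenyl]-3,7-dioxabicyclo[3.3.0]octan-2-one
Product: 14 (1S,4S,5R,8S)-8-(3,4-dihydroxyphenyl)-4-(4-hydroxy-3-methoxyphenyl)-3,7-dioxabicyclo[3.3.0]octan-2-one
Conditions: H2 (1 atm), 10% Pd/C, EtOAc, rt, stopped after uptake of three equivalents
Reagents that add atoms: none
Why: Heterogeneous catalytic hydrogenolysis should cleave the three aryl benzyl ethers faster than the secondary benzylic C4–O3 and C8–O7 bonds in a neutral aprotic solvent, and no stereocentre is touched.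

**Compound list**

1 | 4-(benzyloxy)-3-methoxybenzaldehyde | COc1cc(C=O)ccc1OCc1ccccc1 | starting material
2 | vinylmagnesium bromide | C=C[Mg]Br | starting material
3 | racemic 1-[4-(benzyloxy)-3-methoxyphenyl]prop-2-en-1-ol | COc1cc(C(O)C=C)ccc1OCc1ccccc1 | intermediate
4 | (S)-1-[4-(benzyloxy)-3-methoxyphenyl]prop-2-en-1-ol | COc1cc([C@@H](O)C=C)ccc1OCc1ccccc1 | intermediate
5 | acryloyl chloride | C=CC(=O)Cl | starting material
6 | (S)-1-[4-(benzyloxy)-3-methoxyphenyl]prop-2-en-1-yl acrylate | COc1cc([C@@H](OC(=O)C=C)C=C)ccc1OCc1ccccc1 | intermediate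
7 | (S)-5-[4-(benzyloxy)-3-methoxyphenyl]furan-2(5H)-one | COc1cc([C@H]2OC(=O)C=C2)ccc1OCc1ccccc1 | intermediate
8 | 3,4-bis(benzyloxy)benzaldehyde | O=Cc1ccc(OCc2ccccc2)c(OCc2ccccc2)c1 | starting material
9 | (trimethylsilyl)methanol | C[Si](C)(C)CO | starting material
10 | 1,2-bis(benzyloxy)-4-{bis[(trimethylsilyl)methoxy]methyl}benzene | C[Si](C)(C)COC(OC[Si](C)(C)C)c1ccc(OCc2ccccc2)c(OCc2ccccc2)c1 | intermediate
11 | racemic 1,2-bis(benzyloxy)-4-{chloro[(trimethylsilyl)methoxy]methyl}benzene (α-chloro ether) | C[Si](C)(C)COC(Cl)c1ccc(OCc2ccccc2)c(OCc2ccccc2)c1 | intermediate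
12 | (E)-[3,4-bis(benzyloxy)benzylidene]oxoniomethanide (carbonyl ylide) | [CH2-]/[O+]=C/c1ccc(OCc2ccccc2)c(OCc2ccccc2)c1 | intermediate
13 | (1S,4S,5R,8S)-4-[4-(benzyloxy)-3-methoxyphenyl]-8-[3,4-bis(benzyloxy)phenyl]-3,7-dioxabicyclo[3.3.0]octan-2-one | COc1cc([C@H]2OC(=O)[C@H]3[C@@H]2CO[C@@H]3c2ccc(OCc4ccccc4)c(OCc4ccccc4)c2)ccc1OCc1ccccc1 | intermediate
14 | (1S,4S,5R,8S)-8-(3,4-dihydroxyphenyl)-4-(4-hydroxy-3-methoxyphenyl)-3,7-dioxabicyclo[3.3.0]octan-2-one | COc1cc([C@H]2OC(=O)[C@H]3[C@@H]2CO[C@@H]3c2ccc(O)c(O)c2)ccc1O | target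

**Summary and risks**

Total step count: 7. Longest linear sequence: 6 steps (steps 1, 2, 3, 4, 6, 7).

Steps most likely to fail:

Step 6. What may go wrong: loss of enantiopurity of 7 through fluoride-mediated deprotonation at its aryl-bearing carbon, collapse of the ylide to the oxirane before it is trapped, or poor exo/endo or regiochemical control. The fallback builds the same two bonds one after the other under neutral and acidic conditions. It sets out from 7, whose benzophenone-sensitised photochemical addition of methanol (MeOH, 350 nm; conjugate addition of the hydroxymethyl radical anti to the aryl group) should give (4R,5S)-5-[4-(benzyloxy)-3-methoxyphenyl]-4-(hydroxymethyl)dihydrofuran-2(3H)-one F1. In parallel, 8 is converted with HC(OMe)3 and catalytic TsOH in MeOH into 1,2-bis(benzyloxy)-4-(dimethoxymethyl)benzene F2. Transacetalisation of F2 with F1 (PPTS, CH2Cl2, molecular sieves) should give the mixed acetal (4R,5S)-5-[4-(benzyloxy)-3-methoxyphenyl]-4-({[3,4-bis(benzyloxy)phenyl](methoxy)methoxy}methyl)dihydrofuran-2(3H)-one F3. TMSOTf and i-Pr2NEt (CH2Cl2, −78 °C to 0 °C) should then turn the lactone into its silyl ketene acetal and the acetal into the oxocarbenium ion, which close the C1–C8 bond in an intramolecular Mukaiyama-type aldol addition. The tether enforces cis fusion and the aryl group should take the exo position. The fallback comes back to the route at 13.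

Step 7. What may go wrong: over-reduction, i.e. hydrogenolysis of the benzylic lactone C4–O3 bond (a benzyl-ester-type bond) competing with cleavage of the benzyl ethers. The fallback removes the ester character of that bond before the hydrogenolysis. It sets out from 13, which is saponified (LiOH, THF/H2O, 0 °C) to lithium (2S,3S,4R)-2-[3,4-bis(benzyloxy)phenyl]-4-{(S)-[4-(benzyloxy)-3-methoxyphenyl](hydroxy)methyl}tetrahydrofuran-3-carboxylate F4. Hydrogenolysis of this salt (H2, 10% Pd/C, THF/H2O, rt), in which the benzylic C–O bond is that of a free alcohol in a non-acidic medium and should be cleaved far more slowly, should give lithium (2S,3S,4R)-2-(3,4-dihydroxyphenyl)-4-[(S)-hydroxy(4-hydroxy-3-methoxyphenyl)methyl]tetrahydrofuran-3-carboxylate F5. Acidification (dilute HCl, pH 2 to 3, rt) relactonises the hydroxy acid, and the fallback comes back to the route at 14.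

Step 4. What may go wrong: ionisation with allylic transposition or racemisation of the electron-rich benzylic acrylate 6, or stalling of the metathesis at the electron-poor acrylate. The fallback avoids both the acrylate and the metathesis. It sets out from 1, which with ethynylmagnesium bromide (THF, 0 °C) should give racemic 1-[4-(benzyloxy)-3-methoxyphenyl]prop-2-yn-1-ol F6. The same lipase resolution (Novozym 435, vinyl acetate, MTBE) should leave (S)-1-[4-(benzyloxy)-3-methoxyphenyl]prop-2-yn-1-ol F7. Double deprotonation (n-BuLi, 2.2 equiv, THF, −78 °C) and carboxylation with CO2 should give (R)-4-[4-(benzyloxy)-3-methoxyphenyl]-4-hydroxybut-2-ynoic acid F8; the spatial arrangement is unchanged and only the priority order alters the descriptor. Semi-hydrogenation (H2, Pd/CaCO3 poisoned with Pb(OAc)2, quinoline, EtOAc) should give the Z-hydroxy acid, which lactonises spontaneously, and the fallback comes back to the route at 7.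

**Further compounds**

F1 | step 6 | (4R,5S)-5-[4-(benzyloxy)-3-methoxyphenyl]-4-(hydroxymethyl)dihydrofuran-2(3H)-one | COc1cc([C@H]2OC(=O)C[C@@H]2CO)ccc1OCc1ccccc1
F2 | step 6 | 1,2-bis(benzyloxy)-4-(dimethoxymethyl)benzene | COC(OC)c1ccc(OCc2ccccc2)c(OCc2ccccc2)c1
F3 | step 6 | (4R,5S)-5-[4-(benzyloxy)-3-methoxyphenyl]-4-({[3,4-bis(benzyloxy)phenyl](methoxy)methoxy}methyl)dihydrofuran-2(3H)-one (both acetal epimers) | COc1cc([C@H]2OC(=O)C[C@@H]2COC(OC)c2ccc(OCc3ccccc3)c(OCc3ccccc3)c2)ccc1OCc1ccccc1
F4 | step 7 | lithium (2S,3S,4R)-2-[3,4-bis(benzyloxy)phenyl]-4-{(S)-[4-(benzyloxy)-3-methoxyphenyl](hydroxy)methyl}tetrahydrofuran-3-carboxylate | COc1cc([C@@H](O)[C@H]2CO[C@H](c3ccc(OCc4ccccc4)c(OCc4ccccc4)c3)[C@H]2C(=O)[O-])ccc1OCc1ccccc1.[Li+]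
F5 | step 7 | lithium (2S,3S,4R)-2-(3,4-dihydroxyphenyl)-4-[(S)-hydroxy(4-hydroxy-3-methoxyphenyl)methyl]tetrahydrofuran-3-carboxylate | COc1cc([C@@H](O)[C@H]2CO[C@H](c3ccc(O)c(O)c3)[C@H]2C(=O)[O-])ccc1O.[Li+]
F6 | step 4 | racemic 1-[4-(benzyloxy)-3-methoxyphenyl]prop-2-yn-1-ol | COc1cc(C(O)C#C)ccc1OCc1ccccc1
F7 | step 4 | (S)-1-[4-(benzyloxy)-3-methoxyphenyl]prop-2-yn-1-ol | COc1cc([C@@H](O)C#C)ccc1OCc1ccccc1
F8 | step 4 | (R)-4-[4-(benzyloxy)-3-methoxyphenyl]-4-hydroxybut-2-ynoic acid | COc1cc([C@@H](O)C#CC(=O)O)ccc1OCc1ccccc1
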